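The quinone ring is opened at the bond between the hydroxyl-bearing carbon beside the side-chain carbon and the carbonyl carbon beside the methyl-bearing carbon. Four ring atoms, C(=O)–C(CH3)=C(OH)–C(=O), are read as a squarate-derived cyclobutenedione; the side-chain carbon and its oxygenated neighbour as a β-ethoxyvinyl unit carrying the C19 chain. Their 1,2-adduct, a 4-hydroxy-4-(2-ethoxyalkenyl)cyclobutenone, is the precursor. Heating opens it to a dienylketene whose 6π-electrocyclisation joins the ketene carbon to the ethoxy-bearing vinyl carbon, two oxygen-bearing carbons of like polarity united pericyclically, closing the six-membered ring; in-flask oxidation gives the fully substituted dialkoxyquinone, and hydrolysis gives the target.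

Key step: step 7

Remark: the enol ether geometry of 9 is left open because step 4 erases and resets it; 13, 16 and 18 are racemic and their stereocentres vanish before the target, whose only stereo element is the (E)-alkene set in step 1.

Step 1
Reactants: 1 hex-1-yne
Product: 3 (E)-1-iodohex-1-ene, via alkenylzirconocene 2 (not isolated)
Conditions: Cp2Zr(H)Cl, THF, rt; then I2, 0 °C
Reagents that add atoms: iodine, II
Why: Hydrozirconation of the terminal alkyne is a syn addition that places zirconium on the terminal carbon, and iodinolysis of the C–Zr bond proceeds with retention, so the (E)-geometry is set by the syn addition (hydrozirconation–iodination).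

Step 2
Reactants: 4 12-bromododec-1-ene; 3 (E)-1-iodohex-1-ene
Product: 6 (E)-1-bromooctadec-13-ene, via alkylborane 5 (not isolated)
Conditions: 9-BBN, THF, 0 °C to rt; then 3, Pd(dppf)Cl2 (cat.), K3PO4 (aq), DMF, rt
Reagents that add atoms: none
Why: 9-BBN hydroborates the terminal alkene at the terminal carbon, and the B-alkyl Suzuki–Miyaura coupling with the vinyl iodide should retain the (E)-geometry while leaving the unactivated primary C–Br bond untouched at room temperature.

Step 3
Reactants: 6 (E)-1-bromooctadec-13-ene; 7 3,3-diethoxyprop-1-ene (acrolein diethyl acetal)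
Product: 9 (16E)-1-ethoxyhenicosa-1,16-diene, via Grignard reagent 8 (not isolated)
Conditions: Mg, THF; then 7, CuBr (5 mol %), THF, −10 °C to rt; H2O quench
Reagents that add atoms: none
Why: Copper-catalysed SN2′ substitution of the allylic acetal by the Grignard reagent attacks the terminal CH2 and expels ethoxide, which should give the enol ether three carbons longer and thereby supplies the odd-numbered chain from an even-numbered bromide.

Step 4
Reactants: 9 (16E)-1-ethoxyhenicosa-1,16-diene
Product: 11 (1Z,16E)-2-bromo-1-ethoxyhenicosa-1,16-diene, via dibromo ether 10 (not isolated)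
Conditions: Br2 (1.0 equiv), CH2Cl2, −78 °C; then iPr2NEt, −78 °C to 40 °C
Reagents that add atoms: bromine, BrBr
Why: The enol ether is far more nucleophilic than the isolated chain alkene, so one equivalent of Br2 at −78 °C should add only there, and amine-induced loss of HBr from the α-bromo ether (ionisation to the oxocarbenium ion, deprotonation at C2) is the known bromination–dehydrobromination route to β-bromo enol ethers, expected to favour the Z isomer with the chain trans to ethoxy.

Step 5
Reactants: 12 dimethyl squarate
Product: 14 3-methoxy-4-methylcyclobut-3-ene-1,2-dione, via carbinol 13 (not isolated)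
Conditions: MeLi, THF, −78 °C; 1 M HCl quench; then conc. HCl (cat.), CH2Cl2, rt
Reagents that add atoms: methyllithium, [Li]C
Why: MeLi adds 1,2 to one squarate carbonyl and acid-catalysed hydrolysis of the adduct releases methanol to give the cyclobutenedione, the standard mono-substitution sequence of squaric esters.

Step 6
Reactants: 11 (1Z,16E)-2-bromo-1-ethoxyhenicosa-1,16-diene; 14 3-methoxy-4-methylcyclobut-3-ene-1,2-dione
Product: 16 4-[(1Z,16E)-1-ethoxyhenicosa-1,16-dien-2-yl]-4-hydroxy-3-methoxy-2-methylcyclobut-2-en-1-one (racemic), via vinyllithium 15 (not isolated)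
Conditions: t-BuLi (2 equiv), THF/Et2O, −78 °C; then 14, −78 °C; H2O quench
Reagents that add atoms: none
Why: Bromine–lithium exchange retains the alkene geometry and gives a vinyllithium stabilised by Li···O chelation, which should add 1,2 to the more electrophilic ketone carbonyl of 14 (the one beside the methoxy-bearing carbon, the other being a vinylogous ester carbonyl); the new carbinol centre forms racemic and is destroyed in step 7.

Step 7
Reactants: 16 4-[(1Z,16E)-1-ethoxyhenicosa-1,16-dien-2-yl]-4-hydroxy-3-methoxy-2-methylcyclobut-2-en-1-one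
Product: 20 2-ethoxy-5-methoxy-6-methyl-3-[(E)-nonadec-14-enyl]cyclohexa-2,5-diene-1,4-dione, via dienylketene 17 (not isolated), via cyclohexadienone 18 (not isolated), via hydroquinone 19 (not isolated)
Conditions: p-xylene, 138 °C (reflux), Ar; then Ag2O, K2CO3, rt
Reagents that add atoms: none
Why: Heating cleaves the C1–C4 bond of the cyclobutenone in a conrotatory 4π-electrocyclic ring opening in which the donor hydroxyl rotates outward, so the ethoxyalkenyl arm lies cis to the ketene in 17; thermal disrotatory 6π-electrocyclisation then bonds the ketene carbon to the ethoxy-bearing vinyl carbon, dienone 18 enolises to hydroquinone 19 and Ag2O dehydrogenates it to quinone 20. The closest known reaction type is the Moore rearrangement, the thermal ring expansion of 4-alkenyl- or 4-aryl-4-hydroxycyclobutenones to hydroquinones and quinones. The six-membered carbocycle is closed by 6π-electrocyclisation of a hexatriene in which the ketene C=C is one of the three π bonds. No stereocentre survives, since the carbinol centre of 16 and C6 of 18 are erased on aromatisation and the remote (E)-alkene is not involved. The step needs the six-ring electrocyclic closure to outrun lactonisation of the ketene by the hydroxyl and polar five-ring closure at the nucleophilic enol ether carbon, and the outward rotation of OH (torquoselectivity) secures this by delivering the Z-dienylketene that can close without bond rotation. The substitution pattern (methyl beside the ketene-derived carbonyl, ethoxy on the new ring carbon beside the side chain) is fixed by the regioselective addition in step 6.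

Step 8
Reactants: 20 2-ethoxy-5-methoxy-6-methyl-3-[(E)-nonadec-14-enyl]cyclohexa-2,5-diene-1,4-dione
Product: 21 2,5-dihydroxy-3-methyl-6-[(E)-nonadec-14-enyl]cyclohexa-2,5-diene-1,4-dione (target)
Conditions: NaOH (2 M aq), EtOH, 60 °C; then HCl (aq) to pH 2
Reagents that add atoms: sodium hydroxide, [Na+].[OH-]
Why: Both alkoxy groups are vinylogous esters and should be displaced by hydroxide through addition–elimination (vinylogous saponification), the dianion being reprotonated by HCl, while the isolated (E)-alkene is inert to aqueous base.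

Compound list
1 | hex-1-yne | CCCCC#C | starting material
2 | (E)-hex-1-enylzirconocene chloride (cyclopentadienyl rings drawn σ-bonded) | CCCC/C=C/[Zr](Cl)(C1C=CC=C1)C1C=CC=C1 | intermediate
3 | (E)-1-iodohex-1-ene | CCCC/C=C/I | intermediate
4 | 12-bromododec-1-ene | C=CCCCCCCCCCCBr | starting material
5 | 9-(12-bromododecyl)-9-borabicyclo[3.3.1]nonane | BrCCCCCCCCCCCCB1C2CCCC1CCC2 | intermediate
6 | (E)-1-bromooctadec-13-ene | CCCC/C=C/CCCCCCCCCCCCBr | intermediate
7 | 3,3-diethoxyprop-1-ene (acrolein diethyl acetal) | C=CC(OCC)OCC | starting material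
8 | (E)-octadec-13-enylmagnesium bromide | CCCC/C=C/CCCCCCCCCCCC[Mg]Br | intermediate
9 | (16E)-1-ethoxyhenicosa-1,16-diene (enol ether geometry mixed) | CCCC/C=C/CCCCCCCCCCCCCC=COCC | intermediate
10 | (16E)-1,2-dibromo-1-ethoxyhenicos-16-ene (diastereomer mixture) | CCCC/C=C/CCCCCCCCCCCCCC(Br)C(Br)OCC | intermediate
11 | (1Z,16E)-2-bromo-1-ethoxyhenicosa-1,16-diene | CCCC/C=C/CCCCCCCCCCCCC/C(Br)=C/OCC | intermediate
12 | dimethyl squarate (3,4-dimethoxycyclobut-3-ene-1,2-dione) | COC1=C(OC)C(=O)C1=O | starting material
13 | 4-hydroxy-2,3-dimethoxy-4-methylcyclobut-2-en-1-one (racemic) | CC1(O)C(OC)=C(OC)C1=O | intermediate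
14 | 3-methoxy-4-methylcyclobut-3-ene-1,2-dione | CC1=C(OC)C(=O)C1=O | intermediate
15 | (16E)-1-ethoxyhenicosa-1,16-dien-2-yllithium, lithium cis to ethoxy | CCCC/C=C/CCCCCCCCCCCCC/C([Li])=C/OCC | intermediate
16 | 4-[(1Z,16E)-1-ethoxyhenicosa-1,16-dien-2-yl]-4-hydroxy-3-methoxy-2-methylcyclobut-2-en-1-one (racemic) | CCCC/C=C/CCCCCCCCCCCCC/C(=C/OCC)C1(O)C(OC)=C(C)C1=O | intermediate
17 | (3Z,5Z)-6-ethoxy-4-hydroxy-3-methoxy-2-methyl-5-[(E)-nonadec-14-enyl]hexa-1,3,5-trien-1-one (dienylketene) | CCCC/C=C/CCCCCCCCCCCCC/C(=C/OCC)/C(O)=C(OC)\C(C)=C=O | intermediate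
18 | 6-ethoxy-4-hydroxy-3-methoxy-2-methyl-5-[(E)-nonadec-14-enyl]cyclohexa-2,4-dien-1-one (racemic) | CCCC/C=C/CCCCCCCCCCCCCC1=C(O)C(OC)=C(C)C(=O)C1OCC | intermediate
19 | 2-ethoxy-5-methoxy-6-methyl-3-[(E)-nonadec-14-enyl]benzene-1,4-diol | CCCC/C=C/CCCCCCCCCCCCCc1c(O)c(OC)c(C)c(O)c1OCC | intermediate
20 | 2-ethoxy-5-methoxy-6-methyl-3-[(E)-nonadec-14-enyl]cyclohexa-2,5-diene-1,4-dione | CCCC/C=C/CCCCCCCCCCCCCC1=C(OCC)C(=O)C(C)=C(OC)C1=O | intermediate
21 | 2,5-dihydroxy-3-methyl-6-[(E)-nonadec-14-enyl]cyclohexa-2,5-diene-1,4-dione | CCCC/C=C/CCCCCCCCCCCCCC1=C(O)C(=O)C(C)=C(O)C1=O | target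

Total step count: 8. Longest linear sequence: 7 steps (steps 1, 2, 3, 4, 6, 7 and 8, from hex-1-yne).

Steps most likely to fail

Step 7 (key step). The ketene may be captured by the free tertiary hydroxyl (lactonisation to a butenolide), the enol ether carbon may close on the ketene in a polar five-ring mode, or ethanol may be lost from the sensitive carbinol before ring opening. The fallback sets out from 16 and comes back at 20. The hydroxyl would be silylated (TMSCl, Et3N, DMAP, CH2Cl2) to the trimethylsilyl ether F1. Thermolysis in p-xylene should then pass through the silyloxy dienylketene F2 and the silyloxy cyclohexadienone F3 to the mono-silylated hydroquinone F4. Oxidation of this with (NH4)2Ce(NO3)6 in aqueous MeCN at 0 °C would remove the silyl group and give 20. A ketene without a free hydroxyl cannot lactonise, and the ring is still closed at the same two carbons.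

Step 4. Bromine may also add to the remote (E)-alkene, the elimination may give an E/Z mixture, and the acid-labile bromo enol ether may hydrolyse during isolation. The fallback sets out from 9 and comes back at 11. Bromoalkoxylation with NBS in EtOH at −40 °C, for which the enol ether is by far the faster partner, would give the bromo acetal F5. Elimination of one ethoxy group with TMSOTf and iPr2NEt in CH2Cl2 (acetal-to-enol-ether conversion under non-acidic work-up) would then give 11.

Step 6. The β-ethoxyvinyllithium may lose lithium ethoxide to give an alkyne, the organolithium may deprotonate the ring methyl of 14 instead of adding, and the carbinol may collapse on work-up. The fallback sets out from 8 and comes back at 20; it brings the oxygen in after ring closure.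
- CuI-catalysed coupling of 8 with 2,3-dibromopropene would give the 2-bromo-1-alkene F6.
- t-BuLi would convert it to the alkenyllithium F7, which has no β-leaving group.
- Addition to 14 would give the carbinol F8.
- The same thermolysis should run through the dienylketene F9 and the cyclohexadienone F10 to the hydroquinone F11, and Ag2O would give the quinone F12, whose only free ring position is the carbon beside the side chain.
- Oxidative conjugate addition of ethanol at that position (EtOH, ZnCl2, air) would give 19, which is oxidised in the flask to 20.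

Further compounds
F1 | step 7 | 4-[(1Z,16E)-1-ethoxyhenicosa-1,16-dien-2-yl]-3-methoxy-2-methyl-4-(trimethylsilyloxy)cyclobut-2-en-1-one | CCCC/C=C/CCCCCCCCCCCCC/C(=C/OCC)C1(O[Si](C)(C)C)C(OC)=C(C)C1=O
F2 | step 7 | (3Z,5Z)-6-ethoxy-3-methoxy-2-methyl-5-[(E)-nonadec-14-enyl]-4-(trimethylsilyloxy)hexa-1,3,5-trien-1-one | CCCC/C=C/CCCCCCCCCCCCC/C(=C/OCC)/C(O[Si](C)(C)C)=C(OC)\C(C)=C=O
F3 | step 7 | 6-ethoxy-3-methoxy-2-methyl-5-[(E)-nonadec-14-enyl]-4-(trimethylsilyloxy)cyclohexa-2,4-dien-1-one | CCCC/C=C/CCCCCCCCCCCCCC1=C(O[Si](C)(C)C)C(OC)=C(C)C(=O)C1OCC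
F4 | step 7 | 2-ethoxy-5-methoxy-6-methyl-3-[(E)-nonadec-14-enyl]-4-(trimethylsilyloxy)phenol | CCCC/C=C/CCCCCCCCCCCCCc1c(O[Si](C)(C)C)c(OC)c(C)c(O)c1OCC
F5 | step 4 | (16E)-2-bromo-1,1-diethoxyhenicos-16-ene | CCCC/C=C/CCCCCCCCCCCCCC(Br)C(OCC)OCC
F6 | step 6 | (16E)-2-bromohenicosa-1,16-diene | CCCC/C=C/CCCCCCCCCCCCCC(Br)=C
F7 | step 6 | (16E)-henicosa-1,16-dien-2-yllithium | CCCC/C=C/CCCCCCCCCCCCCC([Li])=C
F8 | step 6 | 4-[(16E)-henicosa-1,16-dien-2-yl]-4-hydroxy-3-methoxy-2-methylcyclobut-2-en-1-one | CCCC/C=C/CCCCCCCCCCCCCC(=C)C1(O)C(OC)=C(C)C1=O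
F9 | step 6 | (3Z)-4-hydroxy-3-methoxy-2-methyl-5-[(E)-nonadec-14-enyl]hexa-1,3,5-trien-1-one | CCCC/C=C/CCCCCCCCCCCCCC(=C)/C(O)=C(OC)\C(C)=C=O
F10 | step 6 | 4-hydroxy-3-methoxy-2-methyl-5-[(E)-nonadec-14-enyl]cyclohexa-2,4-dien-1-one | CCCC/C=C/CCCCCCCCCCCCCC1=C(O)C(OC)=C(C)C(=O)C1
F11 | step 6 | 2-methoxy-3-methyl-6-[(E)-nonadec-14-enyl]benzene-1,4-diol | CCCC/C=C/CCCCCCCCCCCCCc1cc(O)c(C)c(OC)c1O
F12 | step 6 | 2-methoxy-3-methyl-6-[(E)-nonadec-14-enyl]cyclohexa-2,5-diene-1,4-dione | CCCC/C=C/CCCCCCCCCCCCCC1=CC(=O)C(C)=C(OC)C1=O
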